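**Retrosynthetic overview**

1. The strategy rests on ring A (C1′–C6′): an acylphloroglucinol with the cinnamoyl group on C1′, oxygen on C2′, C4′ and C6′, and the heptenyl carbon C1 on C3′. This is a cinnamoyl tetraketide whose C3′ corresponds to the nucleophilic C3 of a 4-hydroxy-2-pyrone.
2. Key disconnection: the C1′–C2′ bond (Claisen) opens ring A to the 3-substituted 4-hydroxy-6-(cinnamoylmethyl)-2-pyrone 14. Ring A is the only ring formed in the route; the pyrone and the three benzene rings are bought.
3. 14 comes from dianion C-acylation of pyrone 11 with Weinreb amide 12; 11 from cross-metathesis of 10 with 8; 10 from iridium-catalysed branched allylic alkylation of triacetic acid lactone 9 with carbonate 4 (sets C1, R).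
4. 8 comes from Brown allylation of 3-phenylpropanal (sets C5, S); 4 from methyl p-coumarate in three steps.
5. After ring A: 4′-O-silylation, 6′-O-methylation, one buffered fluoride deprotection. Only silyl groups are used, because the doubly benzylic, allylic C1 of the target can ionise in acid.

Key step: step 9

Assumption: the (Ra,Rc,Rc) Feringa-type phosphoramidite is taken to direct the pyronate to the allyl face that gives the (R) centre, by analogy with its sense for cinnamyl carbonates and other nucleophiles; if the sense is opposite, the (Sa,Sc,Sc) ligand is used with no other change.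

**Route**

Step 1
Reactants: 1 methyl (E)-4-hydroxycinnamate
Product: 2 methyl (E)-4-(triisopropylsilyloxy)cinnamate
Conditions: TIPSCl, imidazole, DMF, 0 °C to rt
Reagents that add atoms: triisopropylsilyl chloride, CC(C)[Si](Cl)(C(C)C)C(C)C
Why: Imidazole-promoted silylation of the phenol (silyl ether formation) gives an aryl ether that tolerates hydride, amide base and magnesium methoxide and is later removed by fluoride without acid.

Step 2
Reactants: 2 methyl (E)-4-(triisopropylsilyloxy)cinnamate
Product: 3 (E)-4-(triisopropylsilyloxy)cinnamyl alcohol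
Conditions: DIBAL-H, CH2Cl2, −78 °C; Rochelle salt
Reagents that add atoms: none
Why: DIBAL-H reduces the conjugated ester in 1,2-fashion to the allylic alcohol (ester-to-alcohol hydride reduction) and leaves the E-alkene and the aryl silyl ether untouched.

Step 3
Reactants: 3 (E)-4-(triisopropylsilyloxy)cinnamyl alcohol
Product: 4 methyl (E)-4-(triisopropylsilyloxy)cinnamyl carbonate
Conditions: ClCO2Me, pyridine, CH2Cl2, 0 °C
Reagents that add atoms: methyl chloroformate, COC(=O)Cl
Why: O-acylation of the allylic alcohol with a chloroformate (carbonate formation) installs the leaving group for iridium π-allyl chemistry.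

Step 4
Reactants: 5 3-phenylpropanal
Product: 7 (3S)-1-phenylhex-5-en-3-ol, via borinate ester 6 (not isolated)
Conditions: (+)-Ipc2BOMe [from (−)-α-pinene], allylMgBr, Et2O, 0 °C to rt; then 5, −78 °C; NaOH, H2O2
Reagents that add atoms: allylmagnesium bromide, C=CC[Mg]Br (delivered through (+)-B-allyldiisopinocampheylborane formed in the flask, C=CCB([C@H]1C[C@H]2C[C@@H]([C@@H]1C)C2(C)C)[C@H]1C[C@H]2C[C@@H]([C@@H]1C)C2(C)C)
Why: Brown asymmetric allylboration, in which the (−)-α-pinene-derived allylborane adds through a chair six-membered transition state to the Re face of the aldehyde and so sets the (S) carbinol centre, followed by oxidative cleavage of borinate 6.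

Step 5
Reactants: 7 (3S)-1-phenylhex-5-en-3-ol
Product: 8 (3S)-3-(tert-butyldimethylsilyloxy)-1-phenylhex-5-ene
Conditions: TBSCl, imidazole, DMF, rt
Reagents that add atoms: tert-butyldimethylsilyl chloride, CC(C)(C)[Si](C)(C)Cl
Why: Silylation of the secondary alcohol (silyl ether formation) protects the carbinol through the dianion and methoxide steps without touching its configuration.

Step 6
Reactants: 9 4-hydroxy-6-methyl-2H-pyran-2-one (1.5 equiv); 4 methyl (E)-4-(triisopropylsilyloxy)cinnamyl carbonate
Product: 10 (R)-3-(1-arylallyl)-4-hydroxy-6-methyl-2-pyrone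
Conditions: [Ir(cod)Cl]2 (2 mol %), (Ra,Rc,Rc)-phosphoramidite (4 mol %, activated with n-PrNH2), DBU, THF, rt
Reagents that add atoms: none
Why: Iridium-catalysed asymmetric allylic alkylation of a stabilised carbon nucleophile, in which the cyclometalated Ir–phosphoramidite ionises the carbonate and the soft pyronate C3 attacks the aryl-bearing allyl terminus (branched product) on the face fixed by the ligand to give (R), any O-allylated ether being re-ionised and funnelled to the C-alkylated vinylogous acid.

Step 7
Reactants: 10 (R)-3-(1-arylallyl)-4-hydroxy-6-methyl-2-pyrone; 8 (3S)-3-(tert-butyldimethylsilyloxy)-1-phenylhex-5-ene (3 equiv)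
Product: 11 3-heptenyl-4-hydroxy-6-methyl-2-pyrone (1R,2E,5S)
Conditions: Hoveyda–Grubbs II (5 mol %), CH2Cl2, 40 °C
Reagents that add atoms: none
Why: Olefin cross-metathesis between the hindered allyl-branched terminal alkene and an excess of the unhindered homoallylic ether should give the E-1,2-disubstituted alkene under thermodynamic control, with both stereocentres remote from the reacting carbons.

Step 8
Reactants: 11 3-heptenyl-4-hydroxy-6-methyl-2-pyrone (1R,2E,5S); 12 (E)-N-methoxy-N-methylcinnamamide
Product: 14 3-heptenyl-4-hydroxy-6-(cinnamoylmethyl)-2-pyrone, via tetrahedral Weinreb adduct 13 (not isolated)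
Conditions: LDA (2.3 equiv), THF, −78 to −20 °C; 12, −78 to 0 °C; cold 1 M HCl
Reagents that add atoms: none
Why: Dianion C-acylation with a Weinreb amide, in which the second equivalent of LDA removes a proton of the C6 methyl (vinylogous to the lactone carbonyl, far more acidic than the side-chain C1–H next to the electron-rich pyronate) and the chelated adduct 13 keeps the enone masked until the acid quench.

Step 9
Reactants: 14 3-heptenyl-4-hydroxy-6-(cinnamoylmethyl)-2-pyrone
Product: 16 2′,4′,6′-trihydroxy-3′-heptenyl chalcone, via magnesium triketo ester 15 (not isolated)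
Conditions: Mg(OMe)2 (8 equiv), MeOH/THF, 60 °C; then 1 M HCl to pH 3–4, 0 °C
Reagents that add atoms: none
Why: Methoxide adds to the lactone carbonyl C2 of the magnesium pyronate and opens it to the chelated methyl 3,5,7-triketo ester 15, whose free methylene C6 (between the C5 and the cinnamoyl C7 carbonyls) attacks the ester carbon as a magnesium enolate, expels methoxide and gives a cyclohexanetrione that tautomerises irreversibly to the acylphloroglucinol. The closest known reaction is the magnesium methoxide conversion of 6-(2-oxoalkyl)-4-hydroxy-2-pyrones and 3,5,7-triketo esters into acylphloroglucinols, the laboratory counterpart of the chalcone synthase cyclisation. Ring A closes in a 6-(enolexo)-exo-trig Claisen (Dieckmann-type) mode that forms the C1′–C2′ bond. No stereocentre is created, since C2 of 15 becomes the aromatic C3′, and the side-chain centres C1 and C5 carry no proton acidic to methoxide and pass through unchanged. The step needs Claisen over aldol selectivity, and the C2 substituent secures it: it makes C2 the least acidic and most hindered carbon acid and keeps the ester un-enolised, an aldol attack of C2 on the C7 ketone would give a quaternary carbon that cannot aromatise and reverts, and relactonisation only returns 14. The magnesium phenolate holds the 2′,6′-dihydroxychalcone open until the cold acid quench, after which 16 is carried on at once.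

Step 10
Reactants: 16 2′,4′,6′-trihydroxy-3′-heptenyl chalcone
Product: 17 4′-O-triisopropylsilyl chalcone
Conditions: TIPSCl (1.05 equiv), imidazole, DMF, 0 °C
Reagents that add atoms: triisopropylsilyl chloride, CC(C)[Si](Cl)(C(C)C)C(C)C
Why: Selective silylation of the most acidic phenol, since the 4′-hydroxyl para to the ketone is the only one that cannot chelate the cinnamoyl carbonyl and should react first with one equivalent of silyl chloride.

Step 11
Reactants: 17 4′-O-triisopropylsilyl chalcone
Product: 18 6′-O-methyl-4′-O-triisopropylsilyl chalcone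
Conditions: MeI, K2CO3, acetone, rt
Reagents that add atoms: iodomethane, CI
Why: Williamson O-methylation of the 2′,6′-dihydroxyaryl ketone stops at the mono-ether because the remaining hydroxyl is locked in the carbonyl chelate, and it should go to O6′, flanked only by H5′, instead of O2′, which is screened by the branched C3′ substituent, while any flavanone formed under base reopens by E1cB to the same phenolate.

Step 12
Reactants: 18 6′-O-methyl-4′-O-triisopropylsilyl chalcone
Product: 19 target
Conditions: TBAF/AcOH (1:1, excess), THF, 0 °C to rt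
Reagents that add atoms: none
Why: Fluoride-induced desilylation cleaves both aryl triisopropylsilyl ethers quickly and the secondary TBS ether more slowly, under buffered near-neutral conditions that avoid acid ionisation at C1 and base-induced closure of the 2′-hydroxychalcone to a flavanone.

**Compound list**

1 | methyl (E)-3-(4-hydroxyphenyl)prop-2-enoate | COC(=O)/C=C/c1ccc(O)cc1 | starting material
2 | methyl (E)-3-[4-(triisopropylsilyloxy)phenyl]prop-2-enoate | COC(=O)/C=C/c1ccc(O[Si](C(C)C)(C(C)C)C(C)C)cc1 | intermediate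
3 | (E)-3-[4-(triisopropylsilyloxy)phenyl]prop-2-en-1-ol | OC/C=C/c1ccc(O[Si](C(C)C)(C(C)C)C(C)C)cc1 | intermediate
4 | methyl (E)-3-[4-(triisopropylsilyloxy)phenyl]prop-2-en-1-yl carbonate | COC(=O)OC/C=C/c1ccc(O[Si](C(C)C)(C(C)C)C(C)C)cc1 | intermediate
5 | 3-phenylpropanal | O=CCCc1ccccc1 | starting material
6 | (3S)-1-phenylhex-5-en-3-yl diisopinocampheylborinate (Ipc groups from (−)-α-pinene) | C=CC[C@@H](OB([C@H]1C[C@H]2C[C@@H]([C@@H]1C)C2(C)C)[C@H]1C[C@H]2C[C@@H]([C@@H]1C)C2(C)C)CCc1ccccc1 | intermediate
7 | (3S)-1-phenylhex-5-en-3-ol | C=CC[C@@H](O)CCc1ccccc1 | intermediate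
8 | tert-butyldimethyl{[(3S)-1-phenylhex-5-en-3-yl]oxy}silane | C=CC[C@@H](O[Si](C)(C)C(C)(C)C)CCc1ccccc1 | intermediate
9 | 4-hydroxy-6-methyl-2H-pyran-2-one (triacetic acid lactone) | CC1=CC(O)=CC(=O)O1 | starting material
10 | 4-hydroxy-6-methyl-3-{(1R)-1-[4-(triisopropylsilyloxy)phenyl]prop-2-en-1-yl}-2H-pyran-2-one | CC1=CC(O)=C([C@H](C=C)c2ccc(O[Si](C(C)C)(C(C)C)C(C)C)cc2)C(=O)O1 | intermediate
11 | 3-{(1R,2E,5S)-5-(tert-butyldimethylsilyloxy)-7-phenyl-1-[4-(triisopropylsilyloxy)phenyl]hept-2-en-1-yl}-4-hydroxy-6-methyl-2H-pyran-2-one | CC1=CC(O)=C([C@H](/C=C/C[C@@H](O[Si](C)(C)C(C)(C)C)CCc2ccccc2)c2ccc(O[Si](C(C)C)(C(C)C)C(C)C)cc2)C(=O)O1 | intermediate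
12 | (E)-N-methoxy-N-methyl-3-phenylprop-2-enamide | CON(C)C(=O)/C=C/c1ccccc1 | starting material
13 | N-methoxy-N-methyl hemiaminal adduct at the side-chain carbon of 14 (present as its lithium chelate; side-chain centres as in 11) | CON(C)C(O)(CC1=CC(O)=C([C@H](/C=C/C[C@@H](O[Si](C)(C)C(C)(C)C)CCc2ccccc2)c2ccc(O[Si](C(C)C)(C(C)C)C(C)C)cc2)C(=O)O1)/C=C/c1ccccc1 | intermediate
14 | 3-{(1R,2E,5S)-5-(tert-butyldimethylsilyloxy)-7-phenyl-1-[4-(triisopropylsilyloxy)phenyl]hept-2-en-1-yl}-4-hydroxy-6-[(E)-2-oxo-4-phenylbut-3-en-1-yl]-2H-pyran-2-one | O=C1OC(CC(=O)/C=C/c2ccccc2)=CC(O)=C1[C@H](/C=C/C[C@@H](O[Si](C)(C)C(C)(C)C)CCc2ccccc2)c2ccc(O[Si](C(C)C)(C(C)C)C(C)C)cc2 | intermediate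
15 | methyl (8E)-3,5,7-trioxo-9-phenylnon-8-enoate carrying the heptenyl side chain of 14 at C2 (magnesium chelate, C2 epimers; side-chain centres spatially as in 14) | COC(=O)C(C(=O)CC(=O)CC(=O)/C=C/c1ccccc1)[C@H](/C=C/C[C@@H](O[Si](C)(C)C(C)(C)C)CCc1ccccc1)c1ccc(O[Si](C(C)C)(C(C)C)C(C)C)cc1 | intermediate
16 | (E)-1-(3-{(1R,2E,5S)-5-(tert-butyldimethylsilyloxy)-7-phenyl-1-[4-(triisopropylsilyloxy)phenyl]hept-2-en-1-yl}-2,4,6-trihydroxyphenyl)-3-phenylprop-2-en-1-one | Oc1cc(O)c([C@H](/C=C/C[C@@H](O[Si](C)(C)C(C)(C)C)CCc2ccccc2)c2ccc(O[Si](C(C)C)(C(C)C)C(C)C)cc2)c(O)c1C(=O)/C=C/c1ccccc1 | intermediate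
17 | (E)-1-(3-{(1R,2E,5S)-5-(tert-butyldimethylsilyloxy)-7-phenyl-1-[4-(triisopropylsilyloxy)phenyl]hept-2-en-1-yl}-2,6-dihydroxy-4-(triisopropylsilyloxy)phenyl)-3-phenylprop-2-en-1-one | Oc1cc(O[Si](C(C)C)(C(C)C)C(C)C)c([C@H](/C=C/C[C@@H](O[Si](C)(C)C(C)(C)C)CCc2ccccc2)c2ccc(O[Si](C(C)C)(C(C)C)C(C)C)cc2)c(O)c1C(=O)/C=C/c1ccccc1 | intermediate
18 | (E)-1-(3-{(1R,2E,5S)-5-(tert-butyldimethylsilyloxy)-7-phenyl-1-[4-(triisopropylsilyloxy)phenyl]hept-2-en-1-yl}-2-hydroxy-6-methoxy-4-(triisopropylsilyloxy)phenyl)-3-phenylprop-2-en-1-one | COc1cc(O[Si](C(C)C)(C(C)C)C(C)C)c([C@H](/C=C/C[C@@H](O[Si](C)(C)C(C)(C)C)CCc2ccccc2)c2ccc(O[Si](C(C)C)(C(C)C)C(C)C)cc2)c(O)c1C(=O)/C=C/c1ccccc1 | intermediate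
19 | (E)-1-{2,4-dihydroxy-3-[(1R,2E,5S)-5-hydroxy-1-(4-hydroxyphenyl)-7-phenylhept-2-en-1-yl]-6-methoxyphenyl}-3-phenylprop-2-en-1-one | COc1cc(O)c([C@H](/C=C/C[C@@H](O)CCc2ccccc2)c2ccc(O)cc2)c(O)c1C(=O)/C=C/c1ccccc1 | target

**Step count and risks**

Total steps: 12. Longest linear sequence: 10 steps (steps 1–3 and 6–12, from methyl p-coumarate).

Steps most likely to fail:

Step 9 (key step). The lactone carbonyl is screened by the branched C3 substituent, so ring opening may be slow and the triketo ester may simply relactonise. Prolonged heating in methoxide may also cleave the aryl silyl ether by methanolysis, and the free 2′,6′-dihydroxychalcone may close to flavanones during work-up.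
Fallback: ring A is made before the stereocentre. Setting out from 9, the dianion is acylated with 12 to give 4-hydroxy-6-[(E)-2-oxo-4-phenylbut-3-en-1-yl]-2H-pyran-2-one F1. This unhindered pyrone is the direct substrate type of the magnesium methoxide Claisen aromatisation and should give 2′,4′,6′-trihydroxychalcone F2, handled as its phenolate. Iridium-catalysed branched C-allylation of the phloroglucinolate with 4 (C3′ and C5′ are equivalent) would give (E)-1-(2,4,6-trihydroxy-3-{(1R)-1-[4-(triisopropylsilyloxy)phenyl]prop-2-en-1-yl}phenyl)-3-phenylprop-2-en-1-one F3. Cross-metathesis of F3 with 8 comes back to the route at 16.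

Step 6. The pyronate is ambident and its conjugate acid is strong, so O-allylation, protonolysis of the cyclometalated catalyst, or erosion of branched selectivity and enantioselectivity may occur.
Fallback: the pyrone is assembled around the stereocentre. Setting out from 4, iridium-catalysed allylic alkylation with methyl acetoacetate (a standard β-keto ester nucleophile) gives methyl (3S)-2-acetyl-3-[4-(triisopropylsilyloxy)phenyl]pent-4-enoate F4 (same spatial sense; the descriptor changes with the CIP priorities). Its dianion (NaH, then n-BuLi) is acetylated at the terminal methyl with N-methoxy-N-methylacetamide to give methyl 2-{(1S)-1-[4-(triisopropylsilyloxy)phenyl]prop-2-en-1-yl}-3,5-dioxohexanoate F5. DBU-mediated lactonisation in hot toluene comes back to the route at 10.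

Step 10. Silylation may compete at the 6′-hydroxyl or go on to the bis-ether, because the 4′-hydroxyl is flanked by the bulky C3′ group, and the base may trigger flavanone closure. The O6′ over O2′ preference of step 11 rests on the same kind of steric argument.
Fallback: the hydroxyls are differentiated by chelation in the flavanone. Setting out from 16, sodium acetate in warm ethanol is used to close the chalcone deliberately to the 5,7-dihydroxyflavanones, drawn as the 6-linked isomer 5,7-dihydroxy-2-phenylchroman-4-one bearing the heptenyl side chain at C6 F6 (the 8-linked isomer and the C2 epimers behave alike). Only the 7-hydroxyl is free of the carbonyl chelate, so TIPSCl/imidazole gives the 7-O-triisopropylsilyl flavanone F7. Iodomethane and potassium carbonate in refluxing acetone then open the 5-hydroxyflavanone by E1cB and methylate the released, less hindered phenolate, coming back to the route at 18.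

**Further compounds**

F1 | step 9 | 4-hydroxy-6-[(E)-2-oxo-4-phenylbut-3-en-1-yl]-2H-pyran-2-one | O=C1C=C(O)C=C(CC(=O)/C=C/c2ccccc2)O1
F2 | step 9 | (E)-3-phenyl-1-(2,4,6-trihydroxyphenyl)prop-2-en-1-one | O=C(/C=C/c1ccccc1)c1c(O)cc(O)cc1O
F3 | step 9 | (E)-1-(2,4,6-trihydroxy-3-{(1R)-1-[4-(triisopropylsilyloxy)phenyl]prop-2-en-1-yl}phenyl)-3-phenylprop-2-en-1-one | Oc1cc(O)c([C@H](C=C)c2ccc(O[Si](C(C)C)(C(C)C)C(C)C)cc2)c(O)c1C(=O)/C=C/c1ccccc1
F4 | step 6 | methyl (3S)-2-acetyl-3-[4-(triisopropylsilyloxy)phenyl]pent-4-enoate (C2 epimers) | COC(=O)C(C(C)=O)[C@H](C=C)c1ccc(O[Si](C(C)C)(C(C)C)C(C)C)cc1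
F5 | step 6 | methyl 2-{(1S)-1-[4-(triisopropylsilyloxy)phenyl]prop-2-en-1-yl}-3,5-dioxohexanoate (C2 epimers) | COC(=O)C(C(=O)CC(C)=O)[C@H](C=C)c1ccc(O[Si](C(C)C)(C(C)C)C(C)C)cc1
F6 | step 10 | 6-{(1R,2E,5S)-5-(tert-butyldimethylsilyloxy)-7-phenyl-1-[4-(triisopropylsilyloxy)phenyl]hept-2-en-1-yl}-5,7-dihydroxy-2-phenylchroman-4-one (C2 epimers) | O=C1CC(c2ccccc2)Oc2cc(O)c([C@H](/C=C/C[C@@H](O[Si](C)(C)C(C)(C)C)CCc3ccccc3)c3ccc(O[Si](C(C)C)(C(C)C)C(C)C)cc3)c(O)c12
F7 | step 10 | 6-{(1R,2E,5S)-5-(tert-butyldimethylsilyloxy)-7-phenyl-1-[4-(triisopropylsilyloxy)phenyl]hept-2-en-1-yl}-5-hydroxy-2-phenyl-7-(triisopropylsilyloxy)chroman-4-one (C2 epimers) | O=C1CC(c2ccccc2)Oc2cc(O[Si](C(C)C)(C(C)C)C(C)C)c([C@H](/C=C/C[C@@H](O[Si](C)(C)C(C)(C)C)CCc3ccccc3)c3ccc(O[Si](C(C)C)(C(C)C)C(C)C)cc3)c(O)c12
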